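Numbering used throughout: ring A is the cyclopentane C1–C5 (C1 quaternary with methyl, C2/C3 methylenes, C4 isopropyl carbinol, C5 fusion CH). Ring B is the cycloheptene C1, C5–C10 (C6 aroyloxy CH, C7 CH2, C8=C9 with methyl on C8, C10 tigloyloxy CH). Bicyclic compounds are named with these locants.

## The problem

The target 27 is a cis-fused bicyclo[5.3.0]decene diester: ring A is joined through the C1–C5 bond to ring B, which carries a 4-hydroxybenzoate at C6 and a tiglate at C10. Five contiguous stereocentres (1R,4R,5S,6R,10S) must be set, with the oxygens at C4, C6 and C10 on one face and the C1 methyl and H5 on the other. Only C1 is an all-carbon centre that cannot be corrected later, so it has to be made in absolute terms. Once fixed, C1 can govern C5 (both ring-B arms must be cis), C4 (addition to a C4 ketone anti to those arms), then C6 (through C5 and C4) and finally C10 (through the shape of the bicycle). Two different esters sit on two secondary alcohols beside a free tertiary hydroxyl, so the order of acylation has to come from the route and not from reagent selectivity. The C10 tiglate is allylic and ionisable, the tertiary carbinol can dehydrate and the phenol ester is base-labile, so the closing steps must be near-neutral. The enabling feature is the C10(O)–C9=C8(CH3) unit: it is the transposition product of a β-alkoxy enone with its carbonyl at C8 and its alkoxy group at C10, and because C1 is quaternary the only enolisable carbon of that vinylogous ester is C7. An aldol bond C6–C7 therefore closes ring B and creates the C6 carbinol in one operation.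

## Retrosynthesis

**27 ⇒ 23 + 24.** The tigloyl C–O bond at C10 and the two silyl groups are removed first (27 ⇒ 26 ⇒ 23 + tiglic acid 24). The tiglate goes on last because it is the allylic, ionisable ester; a fluoride deprotection after it is the only step it has to survive. Alcohol 23 is simpler by one ester, and the forward step must acylate a neopentyl allylic alcohol without isomerising it (Yamaguchi conditions).

**23 ⇒ 22 ⇒ 17 + 20.** C10 is taken back to the ketone 22 and the C6 aroyl C–O bond is cut to hydroxy enone 17 and silyl-protected acid 20 (from 4-hydroxybenzoic acid 18). Acylating C6 while C10 is still a carbonyl means the two secondary hydroxyls are never free together, which the alternative order (reduce first, then differentiate a diol) could not guarantee. The forward reduction must deliver hydride on the face of the C1 methyl.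

**17 ⇒ 15.** The C8–CH3 bond is cut and the carbonyl moved from C10 to C8, the reverse of a Stork–Danheiser transposition. Olefination or enol-triflate coupling at C8 would need C8 and C10 to be differentiated separately; the vinylogous ester 15 stores the C10 oxygen, the olefin position and an electrophilic C8 in one function. The forward step asks for 1,2-addition of a methyl nucleophile to a β-hydroxy vinylogous ester without retro-aldol, then mild acid.

**15 ⇒ 13 (key).** The C6–C7 bond is cut. Cutting C9–C10 or C7–C8 instead would leave no single, unambiguous nucleophile–electrophile pair, whereas 13 has one enolisable methyl and one aldehyde. The cut removes ring B and the C6 stereocentre and leaves a cyclopentane with three stereocentres. The forward reaction needs site-selective enolisation at C7 and facial control at C6.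

**13 ⇒ 12 ⇒ 11 ⇒ 9.** The C10–OMe bond (methanol addition to ynone 11) and the C8–C9 bond (acetylation of alkyne 9) are cut, and C6 is returned to a silyl ether. Methanol addition to an ynone fixes the methoxy group at C10 without ambiguity, which O-methylation of a β-diketone would not. The primary triethylsilyl ether of 12 is oxidised directly, so the C6 alcohol is never free beside the vinylogous ester.

**9 ⇒ 8 ⇒ 7 ⇒ 6.** C9 is removed as a one-carbon homologation of a C10 aldehyde that is stored as lactol 7, itself from lactone 6. The lactone ties O6 to C10, so reduction and homologation release the C6 alcohol and the alkyne together. A nitrile at C1 would reach the alkyne in as many steps but offers no such link to C5.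

**6 ⇒ 5.** The C4–isopropyl bond is cut to keto lactone 5. In the cis-fused bicycle the lactone ring blocks one face at both the α- and β-carbons of the ketone, so addition from the other face sets C4.

**5 ⇒ 3 ⇒ 1.** The C5–C6 bond (hydroxymethylation of silyl enol ether 3) and the C1–CH3 bond (asymmetric conjugate addition to keto ester 1) are cut. Methyl addition to the ester-bearing enone is preferred over cyanide addition to 3-methylcyclopent-2-enone: the enolate is trapped regiospecifically, and C5 is epimerisable, so lactonisation of its cis epimer corrects it relative to C1. The starting material is an achiral, purchasable cyclopentenone.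

## Roads not taken

**Alternative 1:** Ring A would be built onto a preformed cycloheptene by cutting C1–C2, C3–C4 and C4–C5. In the forward sense the Co2(CO)6 complex of the silicon-tethered enyne A2 adds to the C1=C5 olefin and takes up CO, giving the tricyclic cyclopentenone A1 with an Si–O bridge from C2 to O10. Its merit is bond economy: three C–C bonds, the quaternary C1 and the cis fusion arise in one step, and the tether passes the C10 configuration to C1 and C5. In that respect it is better than the chosen plan, whose key step forms one bond. Its weak points are specific to this target. The olefin is trisubstituted and must become a quaternary centre, a poor case for the Pauson–Khand reaction, and silyl-tethered variants tend to lose the tether or give reduced products. A1 also lacks the C8 methyl and the C8=C9 olefin, which would have to be introduced in a saturated C7–C9 chain with no handle. C4 still needs isopropyl addition to an enone carbonyl, and C2=C3 must be reduced and desilylated. Against the shorter core construction, the chosen plan delivers C8, C9 and C10 already encoded in the vinylogous ester 15.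

**Alternative 2:** A cis-decalin is rearranged: in epoxy alcohol A4 the C6–C1 bond migrates to C5 with inversion while C6 becomes a ketone, giving the hydroazulene dione A3. The merits are real. A3 carries the whole skeleton, the C8=C9 methyl enone, both ring-B oxygens at ketone level and the free C4 hydroxyl, so its endgame (two reductions, two acylations) is shorter than the six steps after 15. A decalin is also easier to assemble than a 5–7 system, and the shift is stereospecific at C1 and C5. The weak point is the shift itself: the ring-fusion bond C6–C1 must be antiperiplanar to the breaking C5–O bond, and the exocyclic C6–C7 bond or Payne-type opening can compete. A3 is in addition a β-hydroxy ketone (C4–OH, C6=O) with an epimerisable C5, open to retro-aldol cleavage of ring A under the Lewis acid. Its two ketones must then be reduced and acylated selectively. The chosen plan sets against the shorter endgame a ring closure with only one possible bond (one enolisable carbon, one aldehyde).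

**Alternative 3:** The C1–CH3 and C4–C5 bonds are cut. Me2CuLi adds to C1 of cycloheptenone A6 anti to the C10 silyloxy group, and the C5 enolate closes onto the side-chain isopropyl ketone to give the bicyclic β-hydroxy ketone A5. It is more convergent than the chosen plan and sets C1, C5 and C4 in one flask, where the chosen route needs three substrate-controlled steps. Its weak points: cuprate addition to a β,β-disubstituted enone with a γ-silyloxy group is slow and open to reductive loss of the γ-oxygen, and the silyl chloride usually added to accelerate it would trap the enolate and stop the aldol. The C4 configuration depends on which face of the isopropyl ketone the enolate meets, and the aldol is reversible. Like A1, A5 has a saturated C7–C9 chain, so the C8 methyl and C8=C9 olefin would have to be built outward from the C6 ketone over several steps. The chosen plan accepts a longer, conventional cyclopentane synthesis in exchange for a key step that leaves the carbonyl exactly at C8.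

Key step: step 10

Assumption: keto ester 1 is a purchasable building block, and the ligand enantiomer L in step 1 is the one that delivers methyl to give (R)-3 (L = (4S,5S)- or (4R,5R)-1-(2,6-diethylphenyl)-4,5-diphenyl-3-(2-sulfonatophenyl)imidazolidin-2-ylidene, used as its silver complex [Ag2L2]).

## Route

Step 1
Reactants: 1 methyl 3-oxocyclopent-1-ene-1-carboxylate
Product: 3 methyl (1R)-1-methyl-3-[(triethylsilyl)oxy]cyclopent-2-ene-1-carboxylate, via dimethylaluminium enolate 2 (not isolated)
Conditions: Me3Al (3 equiv), Cu(OTf)2 (5 mol %), [Ag2L2] (2.5 mol %), THF, −78 °C; then Et3SiOTf, −78 → 0 °C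
Reagents that add atoms: trimethylaluminium, C[Al](C)C; triethylsilyl trifluoromethanesulfonate, CC[Si](CC)(CC)OS(=O)(=O)C(F)(F)F
Why: Copper–carbene-catalysed asymmetric conjugate addition of Me3Al to β-substituted cyclopentenones, γ-keto esters included, is an established way to quaternary centres; the ketone is the stronger acceptor, so methyl adds to the ester-bearing carbon and the ligand sets (R) at C1. O-Silylation of the aluminium enolate in the same flask fixes the enolate on the C5 side of the ketone, which base could not achieve later.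

Step 2
Reactants: 3 methyl (1R)-1-methyl-3-[(triethylsilyl)oxy]cyclopent-2-ene-1-carboxylate
Product: 5 keto lactone (3aS,6aR)-6a-methyltetrahydro-1H-cyclopenta[c]furan-1,4(5H)-dione, via hydroxymethyl ketone 4 (not isolated)
Conditions: 37 % aq. HCHO, Sc(OTf)3 (10 mol %), THF, rt; then camphorsulfonic acid (cat.), CH2Cl2, rt
Reagents that add atoms: formaldehyde, C=O
Why: Lewis-acid-catalysed Mukaiyama aldol with aqueous formaldehyde hydroxymethylates the silyl enol ether at C5 only. C5 is epimerisable, and only the epimer with CH2OH cis to the ester can lactonise, so acid funnels both epimers into the cis-fused γ-lactone and fixes C5 (S) relative to C1.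

Step 3
Reactants: 5 keto lactone (3aS,6aR)-6a-methyltetrahydro-1H-cyclopenta[c]furan-1,4(5H)-dione
Product: 6 (3aS,4R,6aR)-4-hydroxy-6a-methyl-4-(propan-2-yl)hexahydro-1H-cyclopenta[c]furan-1-one
Conditions: i-PrMgCl, CeCl3, THF, −78 → −40 °C; aq. NH4Cl
Reagents that add atoms: isopropylmagnesium chloride, CC(C)[Mg]Cl
Why: Organocerium 1,2-addition suppresses enolisation and β-hydride reduction and prefers the ketone to the hindered lactone. The lactone ring occupies one face at both the α- and β-carbons, so isopropyl enters from the face of H5 and the C1 methyl and the new hydroxyl ends up cis to C6 (4R).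

Step 4
Reactants: 6 (3aS,4R,6aR)-4-hydroxy-6a-methyl-4-(propan-2-yl)hexahydro-1H-cyclopenta[c]furan-1-one
Product: 7 lactol (3aS,4R,6aR)-6a-methyl-4-(propan-2-yl)hexahydro-1H-cyclopenta[c]furan-1,4-diol (both C1 anomers)
Conditions: i-Bu2AlH (2.5 equiv), CH2Cl2, −78 °C; aq. KNaC4H4O6
Reagents that add atoms: none
Why: Low-temperature hydride reduction of a γ-lactone stops at the lactol because the aluminium hemiacetal is stable at −78 °C; the first equivalent is consumed by the tertiary hydroxyl and no stereocentre of the ring is touched.

Step 5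
Reactants: 7 lactol (3aS,4R,6aR)-6a-methyl-4-(propan-2-yl)hexahydro-1H-cyclopenta[c]furan-1,4-diol
Product: 8 (1R,2S,3R)-3-ethynyl-2-(hydroxymethyl)-3-methyl-1-(propan-2-yl)cyclopentan-1-ol
Conditions: MeC(O)C(N2)P(O)(OMe)2, K2CO3, MeOH, rt
Reagents that add atoms: dimethyl (1-diazo-2-oxopropyl)phosphonate, CC(=O)C(=[N+]=[N-])P(=O)(OC)OC
Why: Seyferth–Gilbert homologation in its Ohira–Bestmann form acts on lactols through the open hydroxy aldehyde; the alkylidene carbene from an aldehyde rearranges by 1,2-hydrogen shift to the terminal alkyne. C1 has no α-hydrogen, so nothing can epimerise.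

Step 6
Reactants: 8 (1R,2S,3R)-3-ethynyl-2-(hydroxymethyl)-3-methyl-1-(propan-2-yl)cyclopentan-1-ol
Product: 9 triethyl({(1R,2S,3R)-3-ethynyl-3-methyl-1-(propan-2-yl)-2-{[(triethylsilyl)oxy]methyl}cyclopentyl}oxy)silane
Conditions: Et3SiOTf (3 equiv), 2,6-lutidine, CH2Cl2, −78 → 0 °C
Reagents that add atoms: triethylsilyl trifluoromethanesulfonate, CC[Si](CC)(CC)OS(=O)(=O)C(F)(F)F
Why: Silyl triflate with a hindered pyridine base silylates primary and hindered tertiary alcohols alike, so one step gives the robust tertiary ether at C4 and the primary ether at C6 that is later oxidised directly.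

Step 7
Reactants: 9 triethyl({(1R,2S,3R)-3-ethynyl-3-methyl-1-(propan-2-yl)-2-{[(triethylsilyl)oxy]methyl}cyclopentyl}oxy)silane
Product: 11 4-{(1R,2S,3R)-1-methyl-3-(propan-2-yl)-3-[(triethylsilyl)oxy]-2-{[(triethylsilyl)oxy]methyl}cyclopentyl}but-3-yn-2-one, via lithium acetylide 10 (not isolated)
Conditions: n-BuLi, THF, −78 °C; then MeC(O)N(OMe)Me, −78 → 0 °C; aq. NH4Cl
Reagents that add atoms: N-methoxy-N-methylacetamide, CC(=O)N(C)OC
Why: Acylation of a lithium acetylide with a Weinreb amide stops at the ynone because the chelated tetrahedral adduct survives until work-up; this forms the C8–C9 bond and introduces C7 as the methyl ketone.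

Step 8
Reactants: 11 4-{(1R,2S,3R)-1-methyl-3-(propan-2-yl)-3-[(triethylsilyl)oxy]-2-{[(triethylsilyl)oxy]methyl}cyclopentyl}but-3-yn-2-one
Product: 12 (3E)-4-methoxy-4-{(1R,2S,3R)-1-methyl-3-(propan-2-yl)-3-[(triethylsilyl)oxy]-2-{[(triethylsilyl)oxy]methyl}cyclopentyl}but-3-en-2-one
Conditions: NaOMe (0.2 equiv), MeOH–THF, 0 °C
Reagents that add atoms: methanol, CO
Why: Oxa-Michael addition of methoxide to an ynone places the methoxy group at the β-carbon C10 without ambiguity. The allenolate is protonated from the side of the small methoxy group, and the β-alkoxy enone with OMe trans to the acyl group is also the usual thermodynamic isomer, so the (E) geometry with the acyl group cis to C1 is expected; reversible methoxide addition lets any (Z) isomer equilibrate.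

Step 9
Reactants: 12 (3E)-4-methoxy-4-{(1R,2S,3R)-1-methyl-3-(propan-2-yl)-3-[(triethylsilyl)oxy]-2-{[(triethylsilyl)oxy]methyl}cyclopentyl}but-3-en-2-one
Product: 13 (1R,2R,5R)-5-[(1E)-1-methoxy-3-oxobut-1-en-1-yl]-5-methyl-2-(propan-2-yl)-2-[(triethylsilyl)oxy]cyclopentane-1-carbaldehyde
Conditions: (COCl)2 (4 equiv), DMSO (8 equiv), CH2Cl2, −78 → −35 °C; then Et3N, −78 → 0 °C
Reagents that add atoms: none
Why: Under Swern conditions a primary triethylsilyl ether is cleaved and oxidised to the aldehyde in one flask while a hindered tertiary silyl ether is left alone, so the C6 alcohol is never free beside the vinylogous ester. C5 lies between two fully substituted carbons and is not expected to epimerise with Et3N at low temperature.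

Step 10
Reactants: 13 (1R,2R,5R)-5-[(1E)-1-methoxy-3-oxobut-1-en-1-yl]-5-methyl-2-(propan-2-yl)-2-[(triethylsilyl)oxy]cyclopentane-1-carbaldehyde
Product: 15 (1R,4R,5S,6R)-6-hydroxy-10-methoxy-1-methyl-4-(propan-2-yl)-4-[(triethylsilyl)oxy]-cis-bicyclo[5.3.0]dec-9-en-8-one (text numbering: C8 ketone and C9=C10 enol ether), via lithium dienolate 14 (not isolated)
Conditions: LiN(i-Pr)2 (1.1 equiv), THF (0.01 M), −78 °C, substrate added to base; AcOH, −78 °C
Reagents that add atoms: none
Why: The amide base removes a C7 methyl proton, the only α′-hydrogens available, because the γ-carbon of the vinylogous ester (C1) is quaternary and the aldehyde α-hydrogen at C5 is buried between two fully substituted carbons; this gives the cross-conjugated lithium dienolate 14. C7 then adds to the C6 aldehyde; the closest known reaction types are kinetic α′-enolate aldol additions of β-alkoxy enones and amide-base intramolecular aldol closures of keto aldehydes to seven-membered rings. Ring B closes in the 7-(enolendo)-exo-trig mode (both enolate carbons C7 and C8 become ring atoms, the aldehyde C=O stays exocyclic), which is allowed for this ring size. Closure is preorganised by the cis arms on the cyclopentane and by the (E)-enol ether, which holds the acyl group cis to C1 and pointing at C6. The new C6 stereocentre is controlled by C5 and its quaternary neighbour C4: the tethered enolate carbon should approach anti to C4 in a Felkin–Anh arrangement with the carbonyl oxygen between C1 and C4, which gives the (6R) alcohol with O6 anti to H5 and on the face of O4. The step needs site-selective enolisation (secured as stated) and survival of the β-silyloxy aldehyde and the aldolate, for which low temperature, only a slight excess of base and an acidic quench at −78 °C are chosen.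

Step 11
Reactants: 15 (1R,4R,5S,6R)-6-hydroxy-10-methoxy-1-methyl-4-(propan-2-yl)-4-[(triethylsilyl)oxy]-cis-bicyclo[5.3.0]dec-9-en-8-one
Product: 17 (1R,4R,5S,6R)-6-hydroxy-1,8-dimethyl-4-(propan-2-yl)-4-[(triethylsilyl)oxy]-cis-bicyclo[5.3.0]dec-8-en-10-one (text numbering), via tertiary allylic carbinol 16 (not isolated)
Conditions: MeLi (4 equiv), CeCl3, THF, −78 °C; then 1 M aq. HCl, THF, 0 °C
Reagents that add atoms: methyllithium, [Li]C; water, O
Why: Stork–Danheiser transposition: the methylcerium reagent adds 1,2 to the vinylogous ester carbonyl with little enolisation at C7 or retro-aldol of the C6 alkoxide, and dilute acid then ionises the tertiary allylic alcohol and hydrolyses the enol ether to the C10 enone with methyl on C8 and the C8=C9 olefin. No stereocentre is formed, and the tertiary silyl ether should tolerate brief cold acid.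

Step 12
Reactants: 18 4-hydroxybenzoic acid
Product: 20 4-{[tri(propan-2-yl)silyl]oxy}benzoic acid, via bis-silylated ester 19 (not isolated)
Conditions: i-Pr3SiCl (2.2 equiv), imidazole, DMF, rt; then AcOH–THF–H2O, rt
Reagents that add atoms: chlorotri(propan-2-yl)silane, CC(C)[Si](Cl)(C(C)C)C(C)C
Why: Exhaustive silylation followed by mild aqueous acid cleaves the labile silyl ester and keeps the aryl silyl ether, a standard way to mask the phenol so that it cannot be acylated in steps 13 and 15.

Step 13
Reactants: 17 (1R,4R,5S,6R)-6-hydroxy-1,8-dimethyl-4-(propan-2-yl)-4-[(triethylsilyl)oxy]-cis-bicyclo[5.3.0]dec-8-en-10-one; 20 4-{[tri(propan-2-yl)silyl]oxy}benzoic acid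
Product: 22 (1R,4R,5S,6R)-1,8-dimethyl-10-oxo-4-(propan-2-yl)-4-[(triethylsilyl)oxy]-cis-bicyclo[5.3.0]dec-8-en-6-yl 4-{[tri(propan-2-yl)silyl]oxy}benzoate (text numbering), via mixed anhydride 21 (not isolated)
Conditions: 20, 2,4,6-Cl3C6H2COCl, Et3N, THF, rt; then 17, DMAP, toluene, rt → 50 °C
Reagents that add atoms: none
Why: Yamaguchi esterification acylates hindered secondary alcohols through the acylpyridinium ion of the less hindered acyl group of the mixed anhydride; the C6–O bond is untouched, so C6 keeps its configuration, and C6 is the only free hydroxyl at this stage.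

Step 14
Reactants: 22 (1R,4R,5S,6R)-1,8-dimethyl-10-oxo-4-(propan-2-yl)-4-[(triethylsilyl)oxy]-cis-bicyclo[5.3.0]dec-8-en-6-yl 4-{[tri(propan-2-yl)silyl]oxy}benzoate
Product: 23 (1R,4R,5S,6R,10S)-10-hydroxy-1,8-dimethyl-4-(propan-2-yl)-4-[(triethylsilyl)oxy]-cis-bicyclo[5.3.0]dec-8-en-6-yl 4-{[tri(propan-2-yl)silyl]oxy}benzoate (text numbering)
Conditions: NaBH4, CeCl3·7H2O, MeOH, −78 °C
Reagents that add atoms: none
Why: Luche reduction gives clean 1,2-reduction of the enone and spares both esters. Hydride is expected on the convex face carrying the C1 methyl and H5, because the opposite face is screened by the folded cyclopentane with its C4 silyloxy group and by the C6 aroyloxy group; this gives the (10S) alcohol with O10 trans to the C1 methyl.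

Step 15
Reactants: 23 (1R,4R,5S,6R,10S)-10-hydroxy-1,8-dimethyl-4-(propan-2-yl)-4-[(triethylsilyl)oxy]-cis-bicyclo[5.3.0]dec-8-en-6-yl 4-{[tri(propan-2-yl)silyl]oxy}benzoate; 24 tiglic acid ((2E)-2-methylbut-2-enoic acid)
Product: 26 (1R,4R,5S,6R,10S)-1,8-dimethyl-10-{[(2E)-2-methylbut-2-enoyl]oxy}-4-(propan-2-yl)-4-[(triethylsilyl)oxy]-cis-bicyclo[5.3.0]dec-8-en-6-yl 4-{[tri(propan-2-yl)silyl]oxy}benzoate (text numbering), via mixed anhydride 25 (not isolated)
Conditions: 24, 2,4,6-Cl3C6H2COCl, Et3N, toluene, rt; then 23, DMAP, toluene, rt → 60 °C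
Reagents that add atoms: none
Why: Yamaguchi esterification is a standard method for placing tigloyl groups on hindered secondary alcohols; the (E) acid is the stable isomer and is not expected to isomerise, and acylation with retention at C10 avoids any allylic substitution.

Step 16
Reactants: 26 (1R,4R,5S,6R,10S)-1,8-dimethyl-10-{[(2E)-2-methylbut-2-enoyl]oxy}-4-(propan-2-yl)-4-[(triethylsilyl)oxy]-cis-bicyclo[5.3.0]dec-8-en-6-yl 4-{[tri(propan-2-yl)silyl]oxy}benzoate
Product: 27 (1R,4R,5S,6R,10S)-4-hydroxy-1,8-dimethyl-10-{[(2E)-2-methylbut-2-enoyl]oxy}-4-(propan-2-yl)-cis-bicyclo[5.3.0]dec-8-en-6-yl 4-hydroxybenzoate (text numbering; the target)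
Conditions: Bu4NF, AcOH (1:1), THF, 0 °C → rt
Reagents that add atoms: none
Why: Buffered fluoride cleaves the aryl silyl ether and the tertiary triethylsilyl ether in one operation; the acetic acid buffer keeps the medium near neutral so that the allylic tiglate is not ionised and neither ester migrates or hydrolyses.

## Compound list

1 | methyl 3-oxocyclopent-1-ene-1-carboxylate | COC(=O)C1=CC(=O)CC1 | starting material
2 | methyl (1R)-3-[(dimethylalumanyl)oxy]-1-methylcyclopent-2-ene-1-carboxylate (aluminium enolate) | COC(=O)[C@]1(C)CCC(O[Al](C)C)=C1 | intermediate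
3 | methyl (1R)-1-methyl-3-[(triethylsilyl)oxy]cyclopent-2-ene-1-carboxylate | COC(=O)[C@]1(C)CCC(O[Si](CC)(CC)CC)=C1 | intermediate
4 | methyl (1R)-2-(hydroxymethyl)-1-methyl-3-oxocyclopentane-1-carboxylate (both C2 epimers) | COC(=O)[C@]1(C)CCC(=O)C1CO | intermediate
5 | (3aS,6aR)-6a-methyltetrahydro-1H-cyclopenta[c]furan-1,4(5H)-dione | O=C1OC[C@@H]2[C@@]1(C)CCC2=O | intermediate
6 | (3aS,4R,6aR)-4-hydroxy-6a-methyl-4-(propan-2-yl)hexahydro-1H-cyclopenta[c]furan-1-one | O=C1OC[C@@H]2[C@@]1(C)CC[C@@]2(O)C(C)C | intermediate
7 | (3aS,4R,6aR)-6a-methyl-4-(propan-2-yl)hexahydro-1H-cyclopenta[c]furan-1,4-diol (lactol, both anomers) | OC1OC[C@@H]2[C@@]1(C)CC[C@@]2(O)C(C)C | intermediate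
8 | (1R,2S,3R)-3-ethynyl-2-(hydroxymethyl)-3-methyl-1-(propan-2-yl)cyclopentan-1-ol | OC[C@@H]1[C@](C)(C#C)CC[C@@]1(O)C(C)C | intermediate
9 | triethyl({(1R,2S,3R)-3-ethynyl-3-methyl-1-(propan-2-yl)-2-{[(triethylsilyl)oxy]methyl}cyclopentyl}oxy)silane | CC[Si](CC)(CC)OC[C@@H]1[C@](C)(C#C)CC[C@@]1(O[Si](CC)(CC)CC)C(C)C | intermediate
10 | lithium acetylide of 9 | CC[Si](CC)(CC)OC[C@@H]1[C@](C)(C#C[Li])CC[C@@]1(O[Si](CC)(CC)CC)C(C)C | intermediate
11 | 4-{(1R,2S,3R)-1-methyl-3-(propan-2-yl)-3-[(triethylsilyl)oxy]-2-{[(triethylsilyl)oxy]methyl}cyclopentyl}but-3-yn-2-one | CC[Si](CC)(CC)OC[C@@H]1[C@](C)(C#CC(C)=O)CC[C@@]1(O[Si](CC)(CC)CC)C(C)C | intermediate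
12 | (3E)-4-methoxy-4-{(1R,2S,3R)-1-methyl-3-(propan-2-yl)-3-[(triethylsilyl)oxy]-2-{[(triethylsilyl)oxy]methyl}cyclopentyl}but-3-en-2-one | CC[Si](CC)(CC)OC[C@@H]1[C@](C)(/C(OC)=C\C(C)=O)CC[C@@]1(O[Si](CC)(CC)CC)C(C)C | intermediate
13 | (1R,2R,5R)-5-[(1E)-1-methoxy-3-oxobut-1-en-1-yl]-5-methyl-2-(propan-2-yl)-2-[(triethylsilyl)oxy]cyclopentane-1-carbaldehyde | O=C[C@@H]1[C@](C)(/C(OC)=C\C(C)=O)CC[C@@]1(O[Si](CC)(CC)CC)C(C)C | intermediate
14 | lithium dienolate of 13 (C7=C8 enolate) | O=C[C@@H]1[C@](C)(/C(OC)=C\C(=C)O[Li])CC[C@@]1(O[Si](CC)(CC)CC)C(C)C | intermediate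
15 | (1R,4R,5S,6R)-6-hydroxy-10-methoxy-1-methyl-4-(propan-2-yl)-4-[(triethylsilyl)oxy]-cis-bicyclo[5.3.0]dec-9-en-8-one (text numbering) | COC1=CC(=O)C[C@@H](O)[C@@H]2[C@@]1(C)CC[C@@]2(O[Si](CC)(CC)CC)C(C)C | intermediate
16 | (1R,4R,5S,6R)-10-methoxy-1,8-dimethyl-4-(propan-2-yl)-4-[(triethylsilyl)oxy]-cis-bicyclo[5.3.0]dec-9-ene-6,8-diol (C8 epimers, text numbering) | COC1=CC(C)(O)C[C@@H](O)[C@@H]2[C@@]1(C)CC[C@@]2(O[Si](CC)(CC)CC)C(C)C | intermediate
17 | (1R,4R,5S,6R)-6-hydroxy-1,8-dimethyl-4-(propan-2-yl)-4-[(triethylsilyl)oxy]-cis-bicyclo[5.3.0]dec-8-en-10-one (text numbering) | O=C1C=C(C)C[C@@H](O)[C@@H]2[C@@]1(C)CC[C@@]2(O[Si](CC)(CC)CC)C(C)C | intermediate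
18 | 4-hydroxybenzoic acid | OC(=O)c1ccc(O)cc1 | starting material
19 | tri(propan-2-yl)silyl 4-{[tri(propan-2-yl)silyl]oxy}benzoate | CC(C)[Si](C(C)C)(C(C)C)OC(=O)c1ccc(O[Si](C(C)C)(C(C)C)C(C)C)cc1 | intermediate
20 | 4-{[tri(propan-2-yl)silyl]oxy}benzoic acid | OC(=O)c1ccc(O[Si](C(C)C)(C(C)C)C(C)C)cc1 | intermediate
21 | 4-{[tri(propan-2-yl)silyl]oxy}benzoic 2,4,6-trichlorobenzoic anhydride | CC(C)[Si](C(C)C)(C(C)C)Oc1ccc(cc1)C(=O)OC(=O)c1c(Cl)cc(Cl)cc1Cl | intermediate
22 | (1R,4R,5S,6R)-1,8-dimethyl-10-oxo-4-(propan-2-yl)-4-[(triethylsilyl)oxy]-cis-bicyclo[5.3.0]dec-8-en-6-yl 4-{[tri(propan-2-yl)silyl]oxy}benzoate (text numbering) | O=C1C=C(C)C[C@@H](OC(=O)c3ccc(O[Si](C(C)C)(C(C)C)C(C)C)cc3)[C@@H]2[C@@]1(C)CC[C@@]2(O[Si](CC)(CC)CC)C(C)C | intermediate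
23 | (1R,4R,5S,6R,10S)-10-hydroxy-1,8-dimethyl-4-(propan-2-yl)-4-[(triethylsilyl)oxy]-cis-bicyclo[5.3.0]dec-8-en-6-yl 4-{[tri(propan-2-yl)silyl]oxy}benzoate (text numbering) | O[C@H]1C=C(C)C[C@@H](OC(=O)c3ccc(O[Si](C(C)C)(C(C)C)C(C)C)cc3)[C@@H]2[C@@]1(C)CC[C@@]2(O[Si](CC)(CC)CC)C(C)C | intermediate
24 | tiglic acid, (2E)-2-methylbut-2-enoic acid | C/C=C(\C)C(=O)O | starting material
25 | (2E)-2-methylbut-2-enoic 2,4,6-trichlorobenzoic anhydride | C/C=C(\C)C(=O)OC(=O)c1c(Cl)cc(Cl)cc1Cl | intermediate
26 | (1R,4R,5S,6R,10S)-1,8-dimethyl-10-{[(2E)-2-methylbut-2-enoyl]oxy}-4-(propan-2-yl)-4-[(triethylsilyl)oxy]-cis-bicyclo[5.3.0]dec-8-en-6-yl 4-{[tri(propan-2-yl)silyl]oxy}benzoate (text numbering) | C/C=C(\C)C(=O)O[C@H]1C=C(C)C[C@@H](OC(=O)c3ccc(O[Si](C(C)C)(C(C)C)C(C)C)cc3)[C@@H]2[C@@]1(C)CC[C@@]2(O[Si](CC)(CC)CC)C(C)C | intermediate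
27 | (1R,4R,5S,6R,10S)-4-hydroxy-1,8-dimethyl-10-{[(2E)-2-methylbut-2-enoyl]oxy}-4-(propan-2-yl)-cis-bicyclo[5.3.0]dec-8-en-6-yl 4-hydroxybenzoate (text numbering) | C/C=C(\C)C(=O)O[C@H]1C=C(C)C[C@@H](OC(=O)c2ccc(O)cc2)[C@@H]2[C@@]1(C)CC[C@@]2(O)C(C)C | target

## Step count and least certain steps

Total: 16 steps. Longest linear sequence: 15 steps (1 to 27 through steps 1–11 and 13–16); step 12 is a one-step side branch.

**Step 10 (key step).** The most likely failure is poor facial selectivity at C6. The Felkin–Anh preference is modest in a medium-ring closure, and a chelated transition state could turn the aldehyde the other way. A second, less likely failure is proton transfer from C5 to the enolate, followed by loss of silanolate. Fallback for the stereochemical case: setting out from 13, the C6-epimeric aldol product F1 is carried through the conditions of step 11 (carbinol F2, not isolated) to the 6-epi hydroxy enone F3. F3 is then esterified with inversion by a Mitsunobu reaction with acid 20 (PPh3, diisopropyl azodicarboxylate, toluene), which rejoins the route at 22.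

**Step 11.** Retro-aldol fragmentation of the lithium β-alkoxide or enolisation at C7 may compete with 1,2-addition, because the carbonyl of a vinylogous ester is a poor electrophile. In the acid step the C6 hydroxyl may also be captured at C10 as a bridged ketal. Fallback: setting out from 15, the C6 hydroxyl is first silylated (Et3SiCl, imidazole) to the bis-silyl ether F4, so that no alkoxide is present during the addition. The methyl adduct F5 (not isolated) is then treated with aqueous acid, which removes the secondary silyl ether and effects the transposition, returning to 17.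

**Step 14.** Hydride delivery may occur on the wrong face, because the C1 methyl stands on the face from which attack is wanted and the substrate bias is therefore small. Fallback: setting out from 22, the reduction is run under reagent control with a Corey–Bakshi–Shibata catalyst ((S)- or (R)-1-methyl-3,3-diphenyltetrahydro-1H,3H-pyrrolo[1,2-c][1,3,2]oxazaborole with catecholborane, toluene, −78 °C), the enantiomer being chosen to match the required (10S) sense. This returns directly to 23 without new intermediates.

**Step 9.** Loss of the enol ether or attack of the activated sulfoxide at C9 may accompany the one-flask desilylation–oxidation, since hydrogen chloride is present before the amine is added. Fallback: setting out from 12, the primary silyl ether is cleaved selectively with buffered HF·pyridine (pyridine, THF, 0 °C) to the primary alcohol F6. F6 is oxidised at once with Dess–Martin periodinane and NaHCO3 to return to 13.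

**Step 5.** Slow homologation of the hindered lactol is possible: the aldehyde carbon is neopentyl and is present mainly as the closed hemiacetal, so base-induced decomposition of the diazophosphonate may outrun the reaction. Fallback: setting out from 7, a Wittig reaction with the ylide from (chloromethyl)triphenylphosphonium chloride and NaN(SiMe3)2 gives the chloroalkene diol F7. Excess LiN(i-Pr)2 then eliminates hydrogen chloride to return to 8.

## Further compounds

F1 | step 10 | (1R,4R,5S,6S)-6-hydroxy-10-methoxy-1-methyl-4-(propan-2-yl)-4-[(triethylsilyl)oxy]-cis-bicyclo[5.3.0]dec-9-en-8-one (C6 epimer of 15) | COC1=CC(=O)C[C@H](O)[C@@H]2[C@@]1(C)CC[C@@]2(O[Si](CC)(CC)CC)C(C)C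
F2 | step 10 | C6 epimer of carbinol 16 | COC1=CC(C)(O)C[C@H](O)[C@@H]2[C@@]1(C)CC[C@@]2(O[Si](CC)(CC)CC)C(C)C
F3 | step 10 | (1R,4R,5S,6S)-6-hydroxy-1,8-dimethyl-4-(propan-2-yl)-4-[(triethylsilyl)oxy]-cis-bicyclo[5.3.0]dec-8-en-10-one (C6 epimer of 17) | O=C1C=C(C)C[C@H](O)[C@@H]2[C@@]1(C)CC[C@@]2(O[Si](CC)(CC)CC)C(C)C
F4 | step 11 | (1R,4R,5S,6R)-10-methoxy-1-methyl-4-(propan-2-yl)-4,6-bis[(triethylsilyl)oxy]-cis-bicyclo[5.3.0]dec-9-en-8-one | COC1=CC(=O)C[C@@H](O[Si](CC)(CC)CC)[C@@H]2[C@@]1(C)CC[C@@]2(O[Si](CC)(CC)CC)C(C)C
F5 | step 11 | (1R,4R,5S,6R)-10-methoxy-1,8-dimethyl-4-(propan-2-yl)-4,6-bis[(triethylsilyl)oxy]-cis-bicyclo[5.3.0]dec-9-en-8-ol (C8 epimers) | COC1=CC(C)(O)C[C@@H](O[Si](CC)(CC)CC)[C@@H]2[C@@]1(C)CC[C@@]2(O[Si](CC)(CC)CC)C(C)C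
F0 | step 14 | none | none
F6 | step 9 | (3E)-4-{(1R,2S,3R)-2-(hydroxymethyl)-1-methyl-3-(propan-2-yl)-3-[(triethylsilyl)oxy]cyclopentyl}-4-methoxybut-3-en-2-one | OC[C@@H]1[C@](C)(/C(OC)=C\C(C)=O)CC[C@@]1(O[Si](CC)(CC)CC)C(C)C
F7 | step 5 | (1R,2S,3R)-3-(2-chloroethenyl)-2-(hydroxymethyl)-3-methyl-1-(propan-2-yl)cyclopentan-1-ol (E/Z mixture) | OC[C@@H]1[C@](C)(C=CCl)CC[C@@]1(O)C(C)C
A1 | alternative 1 | tricyclic cyclopentenone with Si–O bridge from C2 to O10, C6 tert-butyldimethylsilyl ether | CC(C)[Si]3(C(C)C)O[C@H]1CCC[C@@H](O[Si](C)(C)C(C)(C)C)[C@@H]2[C@@]1(C)C3=CC2=O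
A2 | alternative 1 | 1-methylcycloheptene carrying the C10 (ethynyl)di(propan-2-yl)silyl ether and the C6 tert-butyldimethylsilyl ether | C#C[Si](C(C)C)(C(C)C)O[C@H]1CCC[C@@H](O[Si](C)(C)C(C)(C)C)C=C1C
A3 | alternative 2 | cis-fused hydroazulene-6,10-dione with C8=C9 olefin and free C4 hydroxyl | O=C1C=C(C)CC(=O)[C@@H]2[C@@]1(C)CC[C@@]2(O)C(C)C
A4 | alternative 2 | cis-decalin enone with C6 tertiary hydroxyl and C4–C5 epoxide | O=C1C=C(C)C[C@@]2(O)[C@H]3O[C@@]3(C(C)C)CC[C@@]12C
A5 | alternative 3 | cis-fused bicyclic β-hydroxy ketone with C4 hydroxyl, C6 ketone and C10 tert-butyldimethylsilyl ether | CC(C)(C)[Si](C)(C)O[C@H]1CCCC(=O)[C@@H]2[C@@]1(C)CC[C@@]2(O)C(C)C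
A6 | alternative 3 | cyclohept-2-en-1-one carrying the 4-methyl-3-oxopentyl chain on C1 and the C10 tert-butyldimethylsilyl ether | CC(C)C(=O)CCC1=CC(=O)CCC[C@@H]1O[Si](C)(C)C(C)(C)C
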